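**Retrosynthetic overview**

1. Target 18 ⇐ O‑debenzylation of 17 ⇐ Felkin–Anh/chelation‑controlled hydride reduction of the trans‑3‑aroyl‑4‑benzyl‑tetrahydrofuran 16, which sets the carbinol carbon.
2. 16 ⇐ formal [3+2] "oxygen swap" of (R)‑5‑aryl‑3‑benzyl‑2,3‑dihydrofuran 12 with formaldehyde (MgI2): enol‑ether carbon C4 bonds to the formaldehyde carbon, iodide cuts the old ring O–CH2 bond, the formaldehyde oxygen closes on that CH2, and the old ring oxygen ends as the ketone oxygen.
3. Enabling feature: in the tetrahydrofuran ring, C3 (carrying the benzylic carbinol carbon) lies between an O1–C2H2 unit that is exactly one formaldehyde and the C4–C5H2–O arm. With the carbinol carbon at ketone level, the atoms C(=O)–C3–C4–C5H2 are a masked 2,3‑dihydrofuran, and C3 is enolisable, so cis and trans isomers converge on trans.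
4. 12 ⇐ (R)‑β‑benzyl‑γ‑butyrolactone 9 + aryllithium; 9 ⇐ cyclopropane‑fused lactone 6 [(R)‑epichlorohydrin + diethyl malonate] opened by the aryl Grignard reagent/CuI; both aryl groups come from bromide 3.
5. Ring order: cyclopropane‑fused γ‑lactone → γ‑lactone → 2,3‑dihydrofuran → tetrahydrofuran (last).

Key step: step 6

Abbreviation: Ar = 4‑(benzyloxy)‑3,5‑dimethoxyphenyl; ArCH2 = 4‑(benzyloxy)‑3,5‑dimethoxybenzyl.
Assumption: the trans isomer of the 3‑aroyl‑4‑benzyl‑tetrahydrofuran is taken to be the thermodynamically preferred one, as for other vicinally disubstituted five‑membered rings.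

**Step 1**
Reactants: 1 4‑bromo‑2,6‑dimethoxyphenol; 2 benzyl bromide
Product: 3 2‑(benzyloxy)‑5‑bromo‑1,3‑dimethoxybenzene (ArBr)
Conditions: K2CO3, DMF, 60 °C
Reagents that add atoms: none
Why: Williamson etherification of the acidic 2,6‑dimethoxyphenol; the benzyl ether masks the phenol through the organometallic steps and leaves by hydrogenolysis at the end.

**Step 2**
Reactants: 4 (R)‑epichlorohydrin; 5 diethyl malonate
Product: 6 ethyl (1S,5R)‑2‑oxo‑3‑oxabicyclo[3.1.0]hexane‑1‑carboxylate
Conditions: NaOEt, EtOH, 0 °C to reflux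
Reagents that add atoms: none
Why: malonate–epichlorohydrin annulation (epoxide opening at CH2, re‑closure to the transposed epoxide with loss of chloride, 3‑exo‑tet cyclopropanation with inversion at the stereocentre, lactonisation of the cis ester), so the single stereocentre of 4 fixes both ring‑fusion carbons as (1S,5R).

**Step 3**
Reactants: 3 ArBr; 6 bicyclic lactone
Product: 8 ethyl (4R)‑4‑[4‑(benzyloxy)‑3,5‑dimethoxybenzyl]‑2‑oxotetrahydrofuran‑3‑carboxylate (C3 epimers), via arylmagnesium bromide 7 (not isolated)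
Conditions: 3, Mg, THF, reflux; then CuI (20 mol %), 6, THF, −30 to 0 °C; aq NH4Cl
Reagents that add atoms: none
Why: copper‑catalysed homoconjugate addition of a Grignard reagent to a doubly activated cyclopropane, which occurs at the unhindered cyclopropane CH2 and turns it into the benzylic carbon; the ring‑fusion CH is untouched and becomes C4 (R).

**Step 4**
Reactants: 8 ester lactone
Product: 9 (4R)‑4‑[4‑(benzyloxy)‑3,5‑dimethoxybenzyl]dihydrofuran‑2(3H)‑one
Conditions: LiCl, H2O, DMSO, 140 °C
Reagents that add atoms: none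
Why: Krapcho dealkoxycarbonylation of the malonate‑type ester removes the activating group and the labile C3 centre without touching C4.

**Step 5**
Reactants: 3 ArBr; 9 lactone
Product: 12 (3R)‑5‑[4‑(benzyloxy)‑3,5‑dimethoxyphenyl]‑3‑[4‑(benzyloxy)‑3,5‑dimethoxybenzyl]‑2,3‑dihydrofuran, via aryllithium 10 (not isolated), via hydroxy ketone 11 (not isolated)
Conditions: 3, n‑BuLi, THF, −78 °C; then 9, −78 °C; aq NH4Cl; crude 11, PPTS (5 mol %), 4 Å MS, toluene, 80 °C
Reagents that add atoms: none
Why: bromine–lithium exchange and single addition of the aryllithium to the γ‑lactone (the lithium lactolate persists at −78 °C), then acid‑catalysed cyclodehydration of the γ‑hydroxy ketone to the aryl‑conjugated cyclic enol ether; the stereocentre is not involved.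

**Step 6**
Reactants: 12 dihydrofuran; 13 formaldehyde (charged as paraformaldehyde)
Product: 16 [(3R,4R)‑4‑[4‑(benzyloxy)‑3,5‑dimethoxybenzyl]tetrahydrofuran‑3‑yl][4‑(benzyloxy)‑3,5‑dimethoxyphenyl]methanone, via iodomagnesium iodo aldolate 14 (not isolated), via cis ketone 15 (not isolated)
Conditions: (CH2O)n (2 equiv), MgI2·OEt2 (0.5 equiv), 4 Å MS, toluene–THF 4:1, 50 °C; then DBU (0.3 equiv), rt
Reagents that add atoms: none
Why: Proposed new method: MgI2‑activated formaldehyde is attacked by the enol‑ether carbon C4 of 12 (Prins/Mukaiyama‑type addition; closest known types are Lewis‑acid additions of cyclic enol ethers and silyl enol ethers to aldehydes and the MgI2‑mediated formal [3+2] ring expansion of cyclopropyl ketones with aldehydes), giving an aryl‑stabilised cyclic oxocarbenium ion whose only O‑alkyl carbon, the ring OCH2, is opened by iodide in an SN2 dealkylation (the same event as the known conversion of 4,5‑dihydrofurans into γ‑halo ketones with HX), which unmasks the aryl ketone and leaves iodo aldolate 14. The magnesium alkoxide of 14 then displaces the primary iodide in a 5‑exo‑tet Williamson closure, so the new tetrahydrofuran ring contains the formaldehyde C–O unit, the old ring oxygen has become the ketone oxygen, and MgI2 is returned. The new stereocentre (aroyl‑bearing C3 of the tetrahydrofuran) is first set under substrate control, formaldehyde adding anti to the benzyl group of 12, which after the ring switch corresponds mainly to cis ketone 15; it is then corrected thermodynamically, because this carbon is α to the aryl ketone and DBU equilibrates both epimers through the enol(ate) to the more stable trans ketone 16, whichever face was attacked. The step needs attack at carbon C4 of the enol ether and not hydroxymethylation of the arene rings, a single site of dealkylation and an untouched benzyl‑bearing stereocentre; these are secured by the much higher nucleophilicity of the α‑aryl enol ether than of the alkoxyarenes, by the oxocarbenium ion having only one O–CH2 group, and by the benzyl‑bearing carbon being neither cationic nor enolisable (it is β to the ketone and only adjacent to the SN2 carbon). The overall change is strongly downhill (an enol‑ether C=C and a formaldehyde C=O are traded for a ketone C=O, a C–C bond and a C–O bond), so a sub‑stoichiometric iodide shuttle should suffice.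

**Step 7**
Reactants: 16 trans ketone
Product: 17 (S)‑[(3R,4R)‑4‑[4‑(benzyloxy)‑3,5‑dimethoxybenzyl]tetrahydrofuran‑3‑yl][4‑(benzyloxy)‑3,5‑dimethoxyphenyl]methanol
Conditions: LiBH(s‑Bu)3, THF, −78 °C; then NaOH, H2O2
Reagents that add atoms: none
Why: Felkin–Anh‑controlled hydride addition: the bulky hydride attacks anti to the branched C3–C4 ring bond and past the C3–H, and a chelate through the ring oxygen would expose the same face, so both models predict the (S)‑carbinol from the (3R) ketone.

**Step 8**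
Reactants: 17 dibenzyl ether
Product: 18 4‑[(S)‑hydroxy[(3R,4R)‑4‑(4‑hydroxy‑3,5‑dimethoxybenzyl)tetrahydrofuran‑3‑yl]methyl]‑2,6‑dimethoxyphenol (target)
Conditions: H2 (1 atm), 10% Pd/C, EtOAc, rt
Reagents that add atoms: none
Why: catalytic hydrogenolysis of the two aryl benzyl ethers, which under neutral conditions should be much faster than cleavage of the secondary benzylic C–OH bond; the reaction is stopped after uptake of two equivalents of H2.

**Compound list**

1 | 4‑bromo‑2,6‑dimethoxyphenol | COc1cc(Br)cc(OC)c1O | starting material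
2 | benzyl bromide | BrCc1ccccc1 | starting material
3 | 2‑(benzyloxy)‑5‑bromo‑1,3‑dimethoxybenzene (ArBr) | COc1cc(Br)cc(OC)c1OCc1ccccc1 | intermediate
4 | (R)‑epichlorohydrin [(R)‑2‑(chloromethyl)oxirane] | ClC[C@H]1CO1 | starting material
5 | diethyl malonate | CCOC(=O)CC(=O)OCC | starting material
6 | ethyl (1S,5R)‑2‑oxo‑3‑oxabicyclo[3.1.0]hexane‑1‑carboxylate | CCOC(=O)[C@]12C[C@H]1COC2=O | intermediate
7 | [4‑(benzyloxy)‑3,5‑dimethoxyphenyl]magnesium bromide | COc1cc([Mg]Br)cc(OC)c1OCc1ccccc1 | intermediate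
8 | ethyl (4R)‑4‑[4‑(benzyloxy)‑3,5‑dimethoxybenzyl]‑2‑oxotetrahydrofuran‑3‑carboxylate (C3 epimers) | CCOC(=O)C1[C@@H](Cc2cc(OC)c(OCc3ccccc3)c(OC)c2)COC1=O | intermediate
9 | (4R)‑4‑[4‑(benzyloxy)‑3,5‑dimethoxybenzyl]dihydrofuran‑2(3H)‑one | COc1cc(C[C@H]2COC(=O)C2)cc(OC)c1OCc1ccccc1 | intermediate
10 | [4‑(benzyloxy)‑3,5‑dimethoxyphenyl]lithium | [Li]c1cc(OC)c(OCc2ccccc2)c(OC)c1 | intermediate
11 | (3R)‑1‑[4‑(benzyloxy)‑3,5‑dimethoxyphenyl]‑3‑[4‑(benzyloxy)‑3,5‑dimethoxybenzyl]‑4‑hydroxybutan‑1‑one (in equilibrium with its cyclic hemiketal) | COc1cc(C[C@@H](CO)CC(=O)c2cc(OC)c(OCc3ccccc3)c(OC)c2)cc(OC)c1OCc1ccccc1 | intermediate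
12 | (3R)‑5‑[4‑(benzyloxy)‑3,5‑dimethoxyphenyl]‑3‑[4‑(benzyloxy)‑3,5‑dimethoxybenzyl]‑2,3‑dihydrofuran | COc1cc(C[C@H]2COC(=C2)c2cc(OC)c(OCc3ccccc3)c(OC)c2)cc(OC)c1OCc1ccccc1 | intermediate
13 | formaldehyde (charged as paraformaldehyde) | C=O | starting material
14 | iodomagnesium (3R)‑2‑[4‑(benzyloxy)‑3,5‑dimethoxybenzoyl]‑3‑[4‑(benzyloxy)‑3,5‑dimethoxybenzyl]‑4‑iodobutan‑1‑olate (C2 epimers) | COc1cc(C[C@@H](CI)C(CO[Mg]I)C(=O)c2cc(OC)c(OCc3ccccc3)c(OC)c2)cc(OC)c1OCc1ccccc1 | intermediate
15 | [(3S,4R)‑4‑[4‑(benzyloxy)‑3,5‑dimethoxybenzyl]tetrahydrofuran‑3‑yl][4‑(benzyloxy)‑3,5‑dimethoxyphenyl]methanone (cis) | COc1cc(C[C@H]2COC[C@H]2C(=O)c2cc(OC)c(OCc3ccccc3)c(OC)c2)cc(OC)c1OCc1ccccc1 | intermediate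
16 | [(3R,4R)‑4‑[4‑(benzyloxy)‑3,5‑dimethoxybenzyl]tetrahydrofuran‑3‑yl][4‑(benzyloxy)‑3,5‑dimethoxyphenyl]methanone (trans) | COc1cc(C[C@H]2COC[C@@H]2C(=O)c2cc(OC)c(OCc3ccccc3)c(OC)c2)cc(OC)c1OCc1ccccc1 | intermediate
17 | (S)‑[(3R,4R)‑4‑[4‑(benzyloxy)‑3,5‑dimethoxybenzyl]tetrahydrofuran‑3‑yl][4‑(benzyloxy)‑3,5‑dimethoxyphenyl]methanol | COc1cc(C[C@H]2COC[C@@H]2[C@H](O)c2cc(OC)c(OCc3ccccc3)c(OC)c2)cc(OC)c1OCc1ccccc1 | intermediate
18 | 4‑[(S)‑hydroxy[(3R,4R)‑4‑(4‑hydroxy‑3,5‑dimethoxybenzyl)tetrahydrofuran‑3‑yl]methyl]‑2,6‑dimethoxyphenol | COc1cc(C[C@H]2COC[C@@H]2[C@H](O)c2cc(OC)c(O)c(OC)c2)cc(OC)c1O | target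

**Step count and risks**

Total step count: 8. Longest linear sequence: 7 steps (4 → 6 → 8 → 9 → 12 → 16 → 17 → 18).

Steps most likely to fail:

1. Step 6 (proposed new method). The cascade may stall after the first bond: proton loss from the oxocarbenium ion to an ene‑type hydroxymethyl enol ether, capture of the cation by a second formaldehyde as a 1,3‑dioxane, or proton‑mediated ring opening without C–C bond formation. Hydroxymethylation of the electron‑rich arene rings may also compete. The fallback does the same bond set stepwise with known reactions and sets out from hydroxy ketone 11, isolated after the aqueous work‑up of step 5. Appel iodination (PPh3, I2, imidazole, CH2Cl2, 0 °C) should give (3R)‑1‑[4‑(benzyloxy)‑3,5‑dimethoxyphenyl]‑3‑[4‑(benzyloxy)‑3,5‑dimethoxybenzyl]‑4‑iodobutan‑1‑one F1. TMSOTf/Et3N (CH2Cl2, 0 °C) should then give the (Z)‑trimethylsilyl enol ether F2. Lewis‑acid hydroxymethylation of the silyl enol ether with aqueous formaldehyde [Yb(OTf)3, THF–H2O, rt; Mukaiyama aldol type] should give the iodo aldol (3R)‑2‑(hydroxymethyl)‑4‑iodo ketone F3. Ag2O (CH2Cl2, rt) should close the ring by 5‑exo‑tet etherification without forming an enolate, and catalytic DBU should equilibrate the aroyl‑bearing carbon; the sequence comes back to the route at 16.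

2. Step 7. Facial selectivity of hydride addition may be poor if the two ring bonds at C3 are not differentiated enough. The fallback replaces substrate control by catalyst control: from 16, asymmetric transfer hydrogenation with RuCl(p‑cymene)[(S,S)‑TsDPEN] in HCO2H/Et3N, the (S,S) catalyst being the one that gives (S)‑carbinols from aryl ketones, should lead directly to 17. No new compound is made.

3. Step 5. The aryllithium may add twice if the lactolate collapses early. The fallback changes the acyl donor and sets out from lactone 9. AlMe3‑mediated aminolysis with N,O‑dimethylhydroxylamine hydrochloride (CH2Cl2, 0 °C to rt) should give (3R)‑3‑[4‑(benzyloxy)‑3,5‑dimethoxybenzyl]‑4‑hydroxy‑N‑methoxy‑N‑methylbutanamide F4, used at once. With 2.2 equivalents of Grignard reagent 7 (THF, 0 °C; the first equivalent forms the alkoxide), the chelated tetrahedral intermediate should stop the addition at the ketone stage, and the sequence comes back to the route at 11, which is dehydrated to 12 as before.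

**Further compounds**

F1 | step 6 | (3R)‑1‑[4‑(benzyloxy)‑3,5‑dimethoxyphenyl]‑3‑[4‑(benzyloxy)‑3,5‑dimethoxybenzyl]‑4‑iodobutan‑1‑one | COc1cc(C[C@@H](CI)CC(=O)c2cc(OC)c(OCc3ccccc3)c(OC)c2)cc(OC)c1OCc1ccccc1
F2 | step 6 | {[(1Z,3R)‑1‑[4‑(benzyloxy)‑3,5‑dimethoxyphenyl]‑3‑[4‑(benzyloxy)‑3,5‑dimethoxybenzyl]‑4‑iodobut‑1‑en‑1‑yl]oxy}trimethylsilane | COc1cc(C[C@@H](CI)/C=C(\O[Si](C)(C)C)c2cc(OC)c(OCc3ccccc3)c(OC)c2)cc(OC)c1OCc1ccccc1
F3 | step 6 | (3R)‑1‑[4‑(benzyloxy)‑3,5‑dimethoxyphenyl]‑3‑[4‑(benzyloxy)‑3,5‑dimethoxybenzyl]‑2‑(hydroxymethyl)‑4‑iodobutan‑1‑one (C2 epimers) | COc1cc(C[C@@H](CI)C(CO)C(=O)c2cc(OC)c(OCc3ccccc3)c(OC)c2)cc(OC)c1OCc1ccccc1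
F0 | step 7 | none | none
F4 | step 5 | (3R)‑3‑[4‑(benzyloxy)‑3,5‑dimethoxybenzyl]‑4‑hydroxy‑N‑methoxy‑N‑methylbutanamide | COc1cc(C[C@@H](CO)CC(=O)N(C)OC)cc(OC)c1OCc1ccccc1
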